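**Synthesis outline**

Chain numbering runs from C1 (lactone C=O) to C10 (acetyl CH3). Enabling feature: in the tetrahydropyran ring (O, C4, C5, C6, C7, C8) the oxygen lies between two fully substituted carbons, C4 and C8. Each holds a methyl group and, on the same ring face, a carbon substituent (C3, C9). A C3–C9 bond would turn this ring into an 8-oxabicyclo[3.2.1]octane, the [5+2] adduct of 2,4,6-trimethyl-3-oxidopyrylium with a two-carbon alkyne.
Retrosynthetic cuts, in order: the C7 O–acyl bond (octenoate), C2–C3 (Dieckmann), a reconnection C3=C9 (reverse of an enol ether ozonolysis), then C4–C3 and C8–C9 in one operation.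
Forward ring order: furan, six-membered pyranone (Achmatowicz), oxabicycle holding a temporary 2,5-dihydrofuran ring ([5+2]), monocyclic pyran again (ozonolysis), delta-lactone last. The octenoate is attached at the end.
Stereochemistry: C4 and C8 are cis because the cycloaddition is suprafacial, and their absolute sense comes from the trans-2-phenylcyclohexyl group of the ynol ether (diastereomers separated). C5, C6 and C7 come from exo-face delivery to the bicycle (epoxide oxygen, then syn H/B addition). C2 and C3 come from one cis hydrogenation anti to the axial C4 methyl.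

Key step: step 5

Assumption: 2,4-dimethylfuran is taken as purchasable, and the auxiliary is taken as whichever enantiomer favours, or at least allows separation of, the desired adduct; both enantiomers of the alcohol are equally available.

Step 1
Reactants: 1 2,4-dimethylfuran
Product: 3 1-(3,5-dimethylfuran-2-yl)ethanol (racemic), via furyllithium 2 (not isolated)
Conditions: n-BuLi, THF, 0 °C; MeCHO, −78 °C to rt; H2O
Reagents that add atoms: n-butyllithium [Li]CCCC (lithium stays only in 2); acetaldehyde CC=O
Why: Alpha-lithiation can occur only at the single free alpha position of the furan, and 1,2-addition of the furyllithium to acetaldehyde gives the racemic carbinol, whose stereocentre is erased in step 5.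

Step 2
Reactants: 3 1-(3,5-dimethylfuran-2-yl)ethanol
Product: 4 6-hydroxy-2,4,6-trimethyl-2H-pyran-3(6H)-one (racemic mixture of diastereomers)
Conditions: mCPBA, CH2Cl2, 0 °C
Reagents that add atoms: 3-chloroperoxybenzoic acid OOC(=O)c1cccc(Cl)c1
Why: Achmatowicz rearrangement, in which oxidation of the electron-rich furan, opening to the Z-enedione and closure by the side-chain hydroxyl give the six-membered hemiketal, whose two stereocentres are of no consequence.

Step 3
Reactants: 4 6-hydroxy-2,4,6-trimethyl-2H-pyran-3(6H)-one
Product: 5 6-(tert-butoxycarbonyloxy)-2,4,6-trimethyl-2H-pyran-3(6H)-one (racemic mixture of diastereomers)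
Conditions: Boc2O, DMAP (cat.), CH2Cl2, −30 to 0 °C
Reagents that add atoms: di-tert-butyl dicarbonate CC(C)(C)OC(=O)OC(=O)OC(C)(C)C
Why: DMAP-catalysed O-acylation of the cyclic hemiketal installs a leaving group that later departs as CO2 and tert-butanol instead of a carboxylic acid, and the low temperature keeps the amine from starting ionisation early.

Step 4
Reactants: 6 trans-2-phenylcyclohexanol (the single enantiomer that gives the required C4 and C8 configuration in step 5); 7 trichloroethylene
Product: 10 1-[(trans-2-phenylcyclohexyl)oxy]prop-1-yne, via dichlorovinyl ether 8 (not isolated), via lithium alkoxyacetylide 9 (not isolated)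
Conditions: KH, THF, 0 °C; Cl2C=CHCl, −50 °C to rt; n-BuLi (2.5 equiv), −78 to −40 °C; MeI, DMPU, −78 °C to rt
Reagents that add atoms: n-butyllithium [Li]CCCC (lithium stays only in 9); iodomethane CI
Why: This is the established one-pot ynol ether synthesis (alkoxide addition–elimination on trichloroethylene, dehydrochlorination and chlorine–lithium exchange with n-BuLi, C-methylation of the acetylide), and none of its stages touches the two stereocentres of the auxiliary.

Step 5
Reactants: 5 6-(tert-butoxycarbonyloxy)-2,4,6-trimethyl-2H-pyran-3(6H)-one; 10 1-[(trans-2-phenylcyclohexyl)oxy]prop-1-yne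
Product: 12 (1S,5S)-1,3,5,7-tetramethyl-6-[(trans-2-phenylcyclohexyl)oxy]-8-oxabicyclo[3.2.1]octa-3,6-dien-2-one (C8 and C4 bridgeheads; C7 ketone; C6=C5 enone alkene; C9=C3 bridge enol ether), via oxidopyrylium ylide 11 (not isolated)
Conditions: Et3N, CH2Cl2, 23 °C, 5 (2 equiv) added slowly to 10; diastereomers separated on Et3N-washed silica gel
Reagents that add atoms: none
Why: Proposed new method: Et3N removes the C8 proton of 5 and tert-butyl carbonate departs (it collapses to CO2 and tert-butanol, so no acid reaches the ynol ether), which gives the planar ylide 11; this adds through its two oxygen-flanked termini to the triple bond of 10 in a concerted suprafacial [5+2] cycloaddition that makes C8–C9 and C4–C3 at the same time. The closest known reaction type is the base-mediated intermolecular [5+2] cycloaddition of pyranone-derived 3-oxidopyrylium ylides with vinyl ethers and with acceptor alkynes, and an ynol ether, not yet tried, joins the donor character of the first class to the slim linear shape of the second. Both new rings, the seven-membered carbocycle C3–C4–C5–C6–C7–C8–C9 and the 2,5-dihydrofuran O–C4–C3–C9–C8, close in cycloaddition mode with two bonds formed together, so no endo or exo ring-closure issue and, with an alkyne, no endo or exo adduct issue arises. The new stereocentres C4 and C8 are held cis by the suprafacial bridging of a flat ring, and their absolute configuration depends on which ylide face is attacked, which the phenyl-shielded auxiliary on the alkyne oxygen biases and the separation of the two diastereomeric adducts secures. The step needs the nucleophilic methyl-bearing alkyne carbon to bond to the ylide terminus next to the oxido carbon (C8) and the alkoxy-bearing carbon to bond to C4, which is the orientation that vinyl ethers show with these ylides and follows from the polarisation of the ynol ether. It also needs cycloaddition to outrun ylide dimerisation, which the three methyl groups on the ylide and the slow addition of 5 to 10 favour.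

Step 6
Reactants: 12 cycloadduct
Product: 13 exo C5–C6 epoxy ketone (epoxide oxygen syn to the oxygen bridge and anti to the C3=C9 bridge)
Conditions: 30% aq. H2O2, NaOH, MeOH, 0 °C to rt
Reagents that add atoms: hydrogen peroxide OO
Why: Weitz–Scheffer epoxidation, in which hydroperoxide adds to C5 of the enone from the open exo face and so fixes the C5–O stereocentre, while the electron-rich enol ether is inert to a nucleophilic oxidant.

Step 7
Reactants: 13 exo epoxy ketone
Product: 15 2-exo-hydroxy-1,3,5,6-tetramethyl-7-[(trans-2-phenylcyclohexyl)oxy]-8-oxabicyclo[3.2.1]octa-3,6-diene (C5 exo-OH; C6=C7 alkene), via epoxy hydrazone 14 (not isolated)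
Conditions: N2H4·H2O (excess), AcOH (cat.), MeOH, 0 to 50 °C
Reagents that add atoms: hydrazine NN (nitrogen stays only in 14)
Why: Wharton transposition, in which the hydrazone opens the C6–O bond and the vinyl diazene loses N2, so the alkene moves to C6–C7 and the C5–O bond keeps its exo configuration, while excess hydrazine keeps the medium basic enough for the enol ether.

Step 8
Reactants: 15 allylic alcohol
Product: 16 C5 exo-propionate of 15
Conditions: (EtCO)2O, DMAP (cat.), pyridine, rt to 40 °C
Reagents that add atoms: propionic anhydride CCC(=O)OC(=O)CC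
Why: DMAP-catalysed acylation of the hindered secondary alcohol brings in C1, C2 and the C2 methyl group and marks C5 before the second hydroxyl appears.

Step 9
Reactants: 16 allylic propionate
Product: 18 C7 exo-alcohol (C5 exo-propionate; C6 methyl endo; bridge enol ether intact), via alkylborane 17 (not isolated)
Conditions: BH3·THF, THF, 0 °C to rt; Me3NO·2H2O, 0 to 50 °C
Reagents that add atoms: borane B (boron stays only in 17); trimethylamine N-oxide C[N+](C)(C)[O-]
Why: In this hydroboration–oxidation BH3 adds syn from the exo face with boron on the less substituted C7, which sets C6 (H exo, methyl endo) and C7 (O exo, retention on oxidation), while the tetrasubstituted, doubly neopentyl enol ether reacts more slowly and the neutral amine oxide avoids 1,3-acyl migration.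

Step 10
Reactants: 18 C7 alcohol
Product: 19 bicyclic C5 exo-propionate C7 exo-triethylsilyl ether
Conditions: Et3SiOTf, 2,6-lutidine, CH2Cl2, −78 to 0 °C
Reagents that add atoms: triethylsilyl trifluoromethanesulfonate CC[Si](CC)(CC)OS(=O)(=O)C(F)(F)F
Why: A silyl triflate with a hindered pyridine base silylates the axial neopentyl C7 hydroxyl quickly in the cold, which freezes the position of the acyl group and leaves the enol ether unharmed.

Step 11
Reactants: 19 bicyclic silyl ether
Product: 21 tetrahydropyran with the trans-2-phenylcyclohexyl ester (C3) and axial methyl on C4; equatorial O-propionyl (C5), methyl (C6) and OSiEt3 (C7); acetyl (C9–C10) and axial methyl on C8, via methoxy hydroperoxide 20 (not isolated)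
Conditions: O3, CH2Cl2–MeOH (4:1), NaHCO3, Sudan Red 7B, −78 °C; Me2S, −78 °C to rt
Reagents that add atoms: ozone [O-][O+]=O; methanol CO (stays only in 20)
Why: Ozonolysis of the electron-rich enol ether (Criegee mechanism, with the C9 carbonyl oxide trapped by methanol and reduced by Me2S) cleaves C3=C9 into the C3 ester and the C9 methyl ketone without touching a stereocentre, after which the ring relaxes to the chair with the C5, C6 and C7 substituents equatorial.

Step 12
Reactants: 21 keto diester
Product: 22 trans-fused beta-keto delta-lactone drawn as its enol (4-hydroxy-3-methyl-5,6-dihydropyran-2-one fused at C4–C5; C7 OSiEt3; C8 acetyl)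
Conditions: LiN(SiMe3)2 (3.5 equiv), THF, −78 to 0 °C; cold 0.5 M HCl to pH 4
Reagents that add atoms: none
Why: In this Dieckmann-type condensation the propionate enolate on the equatorial C5 oxygen attacks the gauche equatorial C3 ester through a six-membered transition state, expels the recoverable auxiliary alkoxide and is driven by the stabilised beta-keto lactone enolate, while the C10 ketone enolate cannot reach C3 from the diequatorial chair.

Step 13
Reactants: 22 enol lactone
Product: 23 hydroxy lactone with C2 methyl, C3 hydroxyl and C4 methyl all cis (C7 OSiEt3)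
Conditions: H2 (50 bar), Raney Ni, EtOAc, 25 °C, stopped after one equivalent of H2
Reagents that add atoms: none
Why: Heterogeneous cis hydrogenation of 4-hydroxy-5,6-dihydropyran-2-ones over Raney Ni is an established route to cis-3-alkyl-4-hydroxy delta-lactones, both hydrogens arrive opposite the axial C4 methyl and so set C2 and C3 together, and the neopentyl C9 ketone should reduce more slowly.

Step 14
Reactants: 23 hydroxy lactone
Product: 24 C3 O-tert-butyldimethylsilyl, C7 O-triethylsilyl lactone
Conditions: t-BuMe2SiOTf, 2,6-lutidine, CH2Cl2, −20 to 0 °C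
Reagents that add atoms: tert-butyldimethylsilyl trifluoromethanesulfonate CC(C)(C)[Si](C)(C)OS(=O)(=O)C(F)(F)F
Why: Silyl triflate silylation covers the hindered C3 hydroxyl under weakly basic, non-nucleophilic conditions that neither epimerise C2 nor provoke beta-elimination.

Step 15
Reactants: 24 bis-silyl ether
Product: 25 C7 alcohol with C3 O-tert-butyldimethylsilyl retained
Conditions: AcOH–THF–H2O (3:1:1), rt
Reagents that add atoms: none
Why: Mild acid hydrolysis distinguishes the two silyl ethers by size, the triethylsilyl group leaving well before the tert-butyldimethylsilyl group, and it also reverts any C9 silyl enol ether formed in step 14.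

Step 16
Reactants: 25 C7 alcohol; 26 (E)-oct-2-enoic acid
Product: 28 C3 O-tert-butyldimethylsilyl botcinin K, via mixed anhydride 27 (not isolated)
Conditions: 2,4,6-Cl3C6H2COCl, Et3N, toluene, rt; 25, DMAP, toluene, rt to 40 °C
Reagents that add atoms: 2,4,6-trichlorobenzoyl chloride O=C(Cl)c1c(Cl)cc(Cl)cc1Cl (stays only in 27)
Why: In the Yamaguchi esterification the acid is activated as the mixed anhydride and passed by DMAP to the hindered C7 hydroxyl, with retention at C7 and without loss of the E geometry.

Step 17
Reactants: 28 C3 O-silyl botcinin K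
Product: 29 botcinin K, (2R,3S,4R,5S,6S,7R,8R) in the chain numbering
Conditions: HF·pyridine, pyridine, THF, 0 °C to rt
Reagents that add atoms: none
Why: Fluoride-mediated desilylation under buffered non-basic conditions frees the C3 hydroxyl without C2 epimerisation, beta-elimination or acyl migration.

**Compound list**

1 | 2,4-dimethylfuran | Cc1coc(C)c1 | starting material
2 | (3,5-dimethylfuran-2-yl)lithium | [Li]c1oc(C)cc1C | intermediate
3 | 1-(3,5-dimethylfuran-2-yl)ethanol (racemic) | CC(O)c1oc(C)cc1C | intermediate
4 | 6-hydroxy-2,4,6-trimethyl-2H-pyran-3(6H)-one (racemic diastereomer mixture) | CC1OC(C)(O)C=C(C)C1=O | intermediate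
5 | 6-(tert-butoxycarbonyloxy)-2,4,6-trimethyl-2H-pyran-3(6H)-one (racemic diastereomer mixture) | CC1OC(C)(OC(=O)OC(C)(C)C)C=C(C)C1=O | intermediate
6 | trans-2-phenylcyclohexanol (single enantiomer; the auxiliary is drawn without its configuration throughout) | OC1CCCCC1c1ccccc1 | starting material
7 | trichloroethylene | ClC=C(Cl)Cl | starting material
8 | (E)-1,2-dichlorovinyl trans-2-phenylcyclohexyl ether | Cl/C=C(/Cl)OC1CCCCC1c1ccccc1 | intermediate
9 | lithium [(trans-2-phenylcyclohexyl)oxy]acetylide | [Li]C#COC1CCCCC1c1ccccc1 | intermediate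
10 | 1-[(trans-2-phenylcyclohexyl)oxy]prop-1-yne | CC#COC1CCCCC1c1ccccc1 | intermediate
11 | 2,4,6-trimethylpyrylium-3-olate (oxidopyrylium ylide) | Cc1cc(C)[o+]c(C)c1[O-] | intermediate
12 | (1S,5S)-1,3,5,7-tetramethyl-6-[(trans-2-phenylcyclohexyl)oxy]-8-oxabicyclo[3.2.1]octa-3,6-dien-2-one | O=C1C(C)=C[C@]2(C)O[C@@]1(C)C(C)=C2OC3CCCCC3c3ccccc3 | intermediate
13 | exo C5–C6 epoxy ketone of 12 | O=C1[C@]4(C)O[C@@H]4[C@]2(C)O[C@@]1(C)C(C)=C2OC3CCCCC3c3ccccc3 | intermediate
14 | C7 hydrazone of 13 | NN=C1[C@]4(C)O[C@@H]4[C@]2(C)O[C@@]1(C)C(C)=C2OC3CCCCC3c3ccccc3 | intermediate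
15 | transposed allylic alcohol (C5 exo-OH, C6=C7 alkene, C9=C3 enol ether) | CC1=C[C@@]2(C)O[C@@](C)([C@H]1O)C(OC3CCCCC3c3ccccc3)=C2C | intermediate
16 | C5 exo-propionate of 15 | CC1=C[C@@]2(C)O[C@@](C)([C@H]1OC(=O)CC)C(OC3CCCCC3c3ccccc3)=C2C | intermediate
17 | C7 exo-alkylborane (C6 H exo, methyl endo) | B[C@@H]1[C@@H](C)[C@H](OC(=O)CC)[C@]2(C)O[C@@]1(C)C(C)=C2OC3CCCCC3c3ccccc3 | intermediate
18 | C7 exo-alcohol, C5 exo-propionate, C6 endo-methyl bicycle | O[C@@H]1[C@@H](C)[C@H](OC(=O)CC)[C@]2(C)O[C@@]1(C)C(C)=C2OC3CCCCC3c3ccccc3 | intermediate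
19 | C7 exo-triethylsilyl ether of 18 | CC[Si](CC)(CC)O[C@@H]1[C@@H](C)[C@H](OC(=O)CC)[C@]2(C)O[C@@]1(C)C(C)=C2OC3CCCCC3c3ccccc3 | intermediate
20 | ring-opened C3 auxiliary ester with C9 methoxy hydroperoxide (C9 epimers) | CC[Si](CC)(CC)O[C@@H]1[C@@H](C)[C@H](OC(=O)CC)[C@@](C)(C(=O)OC2CCCCC2c2ccccc2)O[C@@]1(C)C(C)(OC)OO | intermediate
21 | monocyclic tetrahydropyran: C4 auxiliary ester, C5 propionate, C7 OSiEt3, C8 acetyl | CC[Si](CC)(CC)O[C@@H]1[C@@H](C)[C@H](OC(=O)CC)[C@@](C)(C(=O)OC2CCCCC2c2ccccc2)O[C@@]1(C)C(C)=O | intermediate
22 | trans-fused beta-keto delta-lactone (enol form) | CC[Si](CC)(CC)O[C@@H]1[C@@H](C)[C@@H]2OC(=O)C(C)=C(O)[C@@]2(C)O[C@@]1(C)C(C)=O | intermediate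
23 | all-cis C2-methyl C3-hydroxy lactone, C7 OSiEt3 | CC[Si](CC)(CC)O[C@@H]1[C@@H](C)[C@@H]2OC(=O)[C@H](C)[C@H](O)[C@@]2(C)O[C@@]1(C)C(C)=O | intermediate
24 | C3 OSi(t-Bu)Me2, C7 OSiEt3 lactone | CC[Si](CC)(CC)O[C@@H]1[C@@H](C)[C@@H]2OC(=O)[C@H](C)[C@H](O[Si](C)(C)C(C)(C)C)[C@@]2(C)O[C@@]1(C)C(C)=O | intermediate
25 | C7 alcohol, C3 OSi(t-Bu)Me2 lactone | O[C@@H]1[C@@H](C)[C@@H]2OC(=O)[C@H](C)[C@H](O[Si](C)(C)C(C)(C)C)[C@@]2(C)O[C@@]1(C)C(C)=O | intermediate
26 | (E)-oct-2-enoic acid | CCCCC/C=C/C(=O)O | starting material
27 | (E)-oct-2-enoic 2,4,6-trichlorobenzoic anhydride | CCCCC/C=C/C(=O)OC(=O)c1c(Cl)cc(Cl)cc1Cl | intermediate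
28 | C3 O-tert-butyldimethylsilyl botcinin K | CCCCC/C=C/C(=O)O[C@@H]1[C@@H](C)[C@@H]2OC(=O)[C@H](C)[C@H](O[Si](C)(C)C(C)(C)C)[C@@]2(C)O[C@@]1(C)C(C)=O | intermediate
29 | botcinin K | CCCCC/C=C/C(=O)O[C@@H]1[C@@H](C)[C@@H]2OC(=O)[C@H](C)[C@H](O)[C@@]2(C)O[C@@]1(C)C(C)=O | target

**Step count and risks**

Total steps: 17. Longest linear sequence: 16 steps (steps 1–3 and 5–17, from 1 to 29). The ynol ether branch contributes step 4.

**Risk 1, step 5 (the labelled step).**
- What may go wrong: ylide dimerisation may outrun bond formation at two methyl-bearing termini, the ynol ether may be consumed by stray proton sources, and orientation or facial bias may be weak.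
- Fallback (known chemistry; sets out from 5, comes back at 22): ylide 11 is released from 5 with Et3N as before. It is trapped with the purchasable acceptor alkyne (prop-1-yn-1-ylsulfonyl)benzene (CC#CS(=O)(=O)c1ccccc1). This dipolarophile class is established with these ylides and places the acceptor-bearing carbon on C4.
- Preparative chromatography on a chiral stationary phase then gives the sulfonyl-bridged dienone F1 as one enantiomer.
- The operations of steps 6 to 10 follow, since the fully substituted electron-poor vinyl sulfone is inert to alkaline peroxide and to borane. Alkaline H2O2 gives the exo epoxy ketone F2. Hydrazine converts it through the epoxy hydrazone F3 (not isolated) into the allylic alcohol F4. Propionic anhydride gives the propionate F5. BH3·THF gives the alkylborane F6 (not isolated), which Me3NO oxidises to the C7 alcohol F7. Et3SiOTf gives the triethylsilyl ether F8.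
- Ozonolysis of the cyclic vinyl sulfone in CH2Cl2–MeOH over NaHCO3 cleaves the bridge with loss of benzenesulfinate, and the sulfonyl-bearing carbon emerges as a methyl ester. This gives the ester methoxy hydroperoxide F9 (not isolated), which Me2S reduces to the keto methyl ester F10.
- LiN(SiMe3)2 closes F10 to 22 with loss of methanol. The small methyl ester also makes this ring closure easier.

**Risk 2, step 7.**
- What may go wrong: hydrazone formation at a ketone flanked by two fully substituted carbons may be so slow that hydrazine opens the epoxide first or forcing conditions erode the enol ether.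
- Fallback (sets out from 13, comes back at 15): the small hydride of NaBH4 (MeOH, 0 °C) reduces the ketone to the epoxy alcohol F11, whose C7 configuration is irrelevant. Heating with 1,1'-thiocarbonyldiimidazole and DMAP in toluene gives the thiocarbonylimidazolide F12.
- Bu3SnH and AIBN at high stannane concentration generate the C7 radical (Barton–McCombie-type initiation). This radical opens the adjacent C6–O bond, and hydrogen transfer to the resulting C5 alkoxyl radical gives 15 with the exo C5–O bond unchanged.

**Risk 3, step 13.**
- What may go wrong: uptake at the tetrasubstituted enol next to quaternary C4 may be slow enough for the C9 ketone to be over-reduced, or delivery may not be fully from one face.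
- Fallback (sets out from 22, comes back at 23): hydrogenation is replaced by hydride reduction and a separate correction of C2. NaBH4 in CH2Cl2–AcOH at 0 °C is the acyloxyborohydride method used for cyclic beta-dicarbonyl compounds, and it spares unactivated hindered ketones. Hydride should attack the keto tautomer anti to the axial C4 methyl and give the correct C3 carbinol, but C2 then settles with its methyl group equatorial, giving the 2-epi hydroxy lactone F13.
- LiN(i-Pr)2 (3.5 equiv, THF, −78 °C) forms the alkoxide lactone enolate, with the C10 ketone enolate as a spectator. A quench with 2,6-di-tert-butyl-4-methylphenol protonates C2 kinetically from the open face opposite the C3 alkoxide and the C4 methyl, which gives 23.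

**Further compounds**

F1 | step 5 | sulfonyl-bridged dienone: 1,3,5,7-tetramethyl-6-(phenylsulfonyl)-8-oxabicyclo[3.2.1]octa-3,6-dien-2-one, bridgehead sense as in 12 | O=C1C(C)=C[C@]2(C)O[C@@]1(C)C(C)=C2S(=O)(=O)c3ccccc3
F2 | step 5 | exo C5–C6 epoxy ketone of F1 | O=C1[C@]4(C)O[C@@H]4[C@]2(C)O[C@@]1(C)C(C)=C2S(=O)(=O)c3ccccc3
F3 | step 5 | epoxy hydrazone of F2 | NN=C1[C@]4(C)O[C@@H]4[C@]2(C)O[C@@]1(C)C(C)=C2S(=O)(=O)c3ccccc3
F4 | step 5 | allylic alcohol (C5 exo-OH, C6=C7 alkene, sulfonyl bridge) | CC1=C[C@@]2(C)O[C@@](C)([C@H]1O)C(S(=O)(=O)c3ccccc3)=C2C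
F5 | step 5 | C5 exo-propionate of F4 | CC1=C[C@@]2(C)O[C@@](C)([C@H]1OC(=O)CC)C(S(=O)(=O)c3ccccc3)=C2C
F6 | step 5 | C7 exo-alkylborane from F5 | B[C@@H]1[C@@H](C)[C@H](OC(=O)CC)[C@]2(C)O[C@@]1(C)C(C)=C2S(=O)(=O)c3ccccc3
F7 | step 5 | C7 exo-alcohol, C5 exo-propionate, sulfonyl bridge | O[C@@H]1[C@@H](C)[C@H](OC(=O)CC)[C@]2(C)O[C@@]1(C)C(C)=C2S(=O)(=O)c3ccccc3
F8 | step 5 | C7 triethylsilyl ether of F7 | CC[Si](CC)(CC)O[C@@H]1[C@@H](C)[C@H](OC(=O)CC)[C@]2(C)O[C@@]1(C)C(C)=C2S(=O)(=O)c3ccccc3
F9 | step 5 | C3 methyl ester with C9 methoxy hydroperoxide (C9 epimers) | CC[Si](CC)(CC)O[C@@H]1[C@@H](C)[C@H](OC(=O)CC)[C@@](C)(C(=O)OC)O[C@@]1(C)C(C)(OC)OO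
F10 | step 5 | keto methyl ester (methyl ester analogue of 21) | CC[Si](CC)(CC)O[C@@H]1[C@@H](C)[C@H](OC(=O)CC)[C@@](C)(C(=O)OC)O[C@@]1(C)C(C)=O
F11 | step 7 | epoxy alcohol from 13 (C7 epimers) | OC1[C@]4(C)O[C@@H]4[C@]2(C)O[C@@]1(C)C(C)=C2OC3CCCCC3c3ccccc3
F12 | step 7 | C7 O-thiocarbonylimidazolide of F11 | S=C(n1ccnc1)OC1[C@]4(C)O[C@@H]4[C@]2(C)O[C@@]1(C)C(C)=C2OC3CCCCC3c3ccccc3
F13 | step 13 | 2-epi hydroxy lactone (C2 methyl trans to C3 hydroxyl) | CC[Si](CC)(CC)O[C@@H]1[C@@H](C)[C@@H]2OC(=O)[C@@H](C)[C@H](O)[C@@]2(C)O[C@@]1(C)C(C)=O
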